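**Plan**

Numbering of the target (bicyclo[8.2.0]dodecane): C1 quaternary (Me), C3 ring CH2, C4 bears the acrylate, C6 bears the prenyl group, C7 bears the methylidene, C10 and C12 are the cyclobutane CH centres.
Enabling feature: C4 carries a 2-(methoxycarbonyl)allyl unit (C4–C(=CH2)–CO2Me), so a carboxyl placed on C3 makes C3–C4 the σ-bond of a γ,δ-unsaturated acid. A retro-Ireland–Claisen cut of C3–C4 then leads to a 14-membered allylic lactone (C3–CO–O–CH2–C(CO2Me)=C4H).
Further cuts: lactone C–O (carboxylate alkylation), the acrylate (Baylis–Hillman), C7–C8 (alkylzinc plus thioester, both methylidenes from ketones), then the cyclobutane piece back through a bicyclo[3.1.1]heptane (alkoxy-radical C–C scission) to farnesoic acid (vinylketene [2+2]).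
Forward order: the cyclobutane first (inside the bridged bicycle), then the side chain, then the 14-membered lactone, and last the ten-membered ring by ring contraction; the helper CO2H on C3 is then removed.
Stereochemistry: C1/C10/C12 relative configuration from the 6E-alkene and the bridged bicycle, absolute configuration by kinetic resolution; C6 by auxiliary-controlled alkylation; C4 by the chiral boron ketene acetal in the [3,3] shift.

Key step: step 19

Assumption: the (S,S)-antipode of the boron controller is taken as the one that delivers the 4S centre in step 19; if the sense proves opposite, the (R,R)-antipode is used in the same step without other change.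

**Route**

Step 1
Reactants: 1 (2E,6E)-farnesol
Product: 2 (2E,6E)-farnesal
Conditions: MnO2, CH2Cl2, rt
Reagents that add atoms: none
Why: MnO2 oxidises the allylic primary alcohol selectively to the enal (allylic oxidation) and leaves the isolated trisubstituted alkenes and the 6E geometry untouched.

Step 2
Reactants: 2 (2E,6E)-farnesal
Product: 3 (2E,6E)-farnesoic acid
Conditions: NaClO2, NaH2PO4, 2-methylbut-2-ene, t-BuOH/H2O, 0 °C to rt
Reagents that add atoms: sodium chlorite, [Na+].[O-]Cl=O
Why: Pinnick oxidation converts the enal to the acid under buffered conditions, with 2-methylbut-2-ene capturing hypochlorite so that the alkenes survive.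

Step 3
Reactants: 3 (2E,6E)-farnesoic acid
Product: 6 rac-(1R,5S,6S)-6-methyl-2-methylidene-6-(4-methylpent-3-en-1-yl)bicyclo[3.1.1]heptan-7-one, via farnesoyl chloride 4 (not isolated), via vinylketene 5 (not isolated)
Conditions: (COCl)2, PhH, rt; concentrate; slow addition to Et3N, PhMe, reflux
Reagents that add atoms: none
Why: Triethylamine removes a γ-hydrogen of the acid chloride to give vinylketene 5, which undergoes an intramolecular ketene–alkene [2+2] cycloaddition (ketene carbonyl carbon to C6, ketene α-carbon to the cation-stabilising C7) that is suprafacial on the 6E-alkene, so the methyl group lies syn and the homoprenyl chain anti to the three-carbon bridge and all three cyclobutane centres are set relative to each other in a racemic bicyclo[3.1.1]heptanone.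

Step 4
Reactants: 6 rac-bicyclic cyclobutanone
Product: 7 rac-(1R,5R,6S)-6-methyl-2-methylidene-6-(4-methylpent-3-en-1-yl)bicyclo[3.1.1]heptane (racemic β-trans-bergamotene)
Conditions: N2H4·H2O, KOH, diethylene glycol, 130 °C then 200 °C
Reagents that add atoms: none
Why: Wolff–Kishner reduction (Huang-Minlon conditions) removes the non-enolisable cyclobutanone carbonyl as N2 without touching the alkenes or the stereocentres.

Step 5
Reactants: 7 racemic β-trans-bergamotene
Product: 8 rac-methyl 3-[(1S,5R,6S)-6-methyl-2-oxobicyclo[3.1.1]heptan-6-yl]propanoate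
Conditions: O3, NaOH, MeOH/CH2Cl2, −78 °C; then Me2S
Reagents that add atoms: ozone, [O-][O+]=O; methanol, CO
Why: Ozonolysis in methanolic NaOH cleaves both alkenes in one operation, the trisubstituted chain alkene ending as the methyl ester and the exocyclic methylene as the ring ketone, so the two new carbonyl groups are differentiated at once.

Step 6
Reactants: 8 racemic keto ester
Product: 9 methyl 3-[(1S,5R,6S)-6-methyl-2-oxobicyclo[3.1.1]heptan-6-yl]propanoate (single enantiomer, recovered ketone)
Conditions: (S)-2-methyl-CBS-oxazaborolidine (20 mol %), BH3·SMe2 (0.3 equiv), THF, −20 °C, stopped a little beyond half conversion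
Reagents that add atoms: none
Why: Kinetic resolution by Corey–Bakshi–Shibata reduction: with the bridgehead carbon as the large group, the (S)-catalyst delivers hydride to the open face (anti to the C6 bridge) only in the unwanted antipode, whereas in 9 the catalyst-preferred face is the one shielded by the syn methyl group, so 9 should be recovered enantioenriched while the antipode is removed as its alcohol.

Step 7
Reactants: 9 keto ester
Product: 10 methyl 3-[(1S,2S,5R,6S)-2-hydroxy-2,6-dimethylbicyclo[3.1.1]heptan-6-yl]propanoate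
Conditions: MeMgBr, THF, −78 °C
Reagents that add atoms: methylmagnesium bromide, C[Mg]Br
Why: Grignard addition to the ketone, much faster than to the methyl ester at −78 °C, should occur from the face anti to the C6 bridge, and the new carbinol centre is destroyed in step 8.

Step 8
Reactants: 10 tertiary alcohol
Product: 11 methyl 3-[(1S,2S,4S)-2-acetyl-4-(2-iodoethyl)-1-methylcyclobutyl]propanoate
Conditions: PhI(OAc)2, I2, cyclohexane, hν (visible), rt
Reagents that add atoms: iodine, II
Why: Suárez alkoxy-radical fragmentation: the hypoiodite gives the C2 alkoxy radical, β-scission of the C2–C3 bond (relief of bicyclic strain, primary radical preferred over a bridgehead cyclobutyl radical as in pinan-2-yloxy radicals) leaves the methyl ketone on the cyclobutane, and iodine traps the primary radical, while the three cyclobutane centres stay untouched.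

Step 9
Reactants: 12 methyl 4,4-dimethoxybutanoate
Product: 13 4,4-dimethoxybutanoic acid
Conditions: LiOH, THF/H2O, rt; then NaH2PO4 to pH about 5
Reagents that add atoms: lithium hydroxide, [Li+].[OH-]
Why: Saponification of the ester under basic conditions, followed by a buffered acidification, keeps the dimethyl acetal intact.

Step 10
Reactants: 13 4,4-dimethoxybutanoic acid; 14 (4R)-4-benzyl-1,3-oxazolidin-2-one
Product: 16 (4R)-4-benzyl-3-(4,4-dimethoxybutanoyl)-1,3-oxazolidin-2-one, via mixed pivalic anhydride 15 (not isolated)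
Conditions: t-BuCOCl, Et3N, THF, −20 °C; then 14, LiCl, −20 °C to rt
Reagents that add atoms: none
Why: N-acylation of the oxazolidinone through the mixed pivalic anhydride (LiCl/Et3N protocol) avoids strong base and acid, so the acetal survives.

Step 11
Reactants: 16 N-acyl oxazolidinone
Product: 18 (4R)-4-benzyl-3-[(2R)-2-(2,2-dimethoxyethyl)-5-methylhex-4-enoyl]-1,3-oxazolidin-2-one, via sodium enolate 17 (not isolated)
Conditions: NaN(SiMe3)2, THF, −78 °C; then prenyl bromide, −78 to −40 °C
Reagents that add atoms: prenyl bromide (1-bromo-3-methylbut-2-ene), CC(C)=CCBr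
Why: Evans asymmetric alkylation: the chelated Z-sodium enolate is alkylated by the allylic bromide on the face opposite the benzyl group of the (R)-auxiliary, which sets the later C6 centre as R.

Step 12
Reactants: 18 alkylated imide
Product: 19 S-ethyl (2R)-2-(2,2-dimethoxyethyl)-5-methylhex-4-enethioate
Conditions: EtSH, n-BuLi, THF, 0 °C
Reagents that add atoms: ethanethiol, CCS
Why: Lithium ethanethiolate attacks the exocyclic imide carbonyl (transthioesterification) without epimerisation and returns the auxiliary.

Step 13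
Reactants: 11 iodo ketone; 19 thioester
Product: 21 methyl 3-[(1S,2S,4R)-2-acetyl-4-[(4R)-4-(2,2-dimethoxyethyl)-7-methyl-3-oxooct-6-en-1-yl]-1-methylcyclobutyl]propanoate, via alkylzinc iodide 20 (not isolated)
Conditions: Zn, LiCl, THF, 40 °C; then 19, PdCl2(PPh3)2 (cat.), PhMe, rt
Reagents that add atoms: none
Why: Zinc insertion into the primary iodide gives an alkylzinc iodide that tolerates the ketone and the ester, and the palladium-catalysed Fukuyama coupling with the thioester forms the C7–C8 bond as a ketone under neutral conditions that leave the adjacent stereocentre untouched.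

Step 14
Reactants: 21 diketone
Product: 22 methyl 3-[(1S,2R,4R)-4-[(4R)-4-(2,2-dimethoxyethyl)-7-methyl-3-methylideneoct-6-en-1-yl]-1-methyl-2-(prop-1-en-2-yl)cyclobutyl]propanoate
Conditions: Zn, CH2Br2, TiCl4 (preformed reagent), THF/CH2Cl2, 0 °C to rt
Reagents that add atoms: dibromomethane, BrCBr
Why: Takai–Lombardo methylenation, a non-basic titanium–zinc methylene transfer, converts both ketones to 1,1-disubstituted alkenes without epimerising the neighbouring centres and without attacking the ester or the acetal.

Step 15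
Reactants: 22 diene acetal ester
Product: 24 3-[(1S,2R,4R)-1-methyl-4-[(4R)-7-methyl-3-methylidene-4-(2-oxoethyl)oct-6-en-1-yl]-2-(prop-1-en-2-yl)cyclobutyl]propanoic acid, via acetal acid 23 (not isolated)
Conditions: LiOH, THF/MeOH/H2O, rt; then AcOH/H2O/THF (pH about 3), 40 °C
Reagents that add atoms: lithium hydroxide, [Li+].[OH-]; water, O
Why: Saponification of the only ester, followed by mild acid hydrolysis of the dimethyl acetal (far faster than protonation of the alkenes at this acidity), frees the acid and the aldehyde.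

Step 16
Reactants: 24 aldehyde acid
Product: 25 3-[(1S,2R,4R)-4-[(4R)-4-[2-hydroxy-3-(methoxycarbonyl)but-3-en-1-yl]-7-methyl-3-methylideneoct-6-en-1-yl]-1-methyl-2-(prop-1-en-2-yl)cyclobutyl]propanoic acid (both carbinol epimers)
Conditions: methyl acrylate (excess), DABCO (3 equiv), MeOH, rt
Reagents that add atoms: methyl acrylate, C=CC(=O)OC
Why: The Morita–Baylis–Hillman reaction of the unhindered aldehyde with methyl acrylate installs the 2-(methoxycarbonyl)allyl alcohol, and the carbinol centre, formed without control, is lost in step 17.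

Step 17
Reactants: 25 Baylis–Hillman alcohol
Product: 26 3-[(1S,2R,4R)-4-[(4R)-4-[(2Z)-3-(bromomethyl)-4-methoxy-4-oxobut-2-en-1-yl]-7-methyl-3-methylideneoct-6-en-1-yl]-1-methyl-2-(prop-1-en-2-yl)cyclobutyl]propanoic acid
Conditions: NBS, Me2S, CH2Cl2, −20 to 0 °C (reagent preformed)
Reagents that add atoms: N-bromosuccinimide, O=C1CCC(=O)N1Br
Why: The bromodimethylsulfonium reagent activates the Baylis–Hillman alcohol and bromide attacks in the SN2' sense, giving the rearranged primary allylic bromide as the favoured Z-2-(bromomethyl)alk-2-enoate.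

Step 18
Reactants: 26 bromo acid
Product: 27 methyl (1S,7E,10R,14R,16R)-1-methyl-11-methylidene-10-(3-methylbut-2-en-1-yl)-4-oxo-16-(prop-1-en-2-yl)-5-oxabicyclo[12.2.0]hexadec-7-ene-7-carboxylate (14-membered lactone)
Conditions: Cs2CO3, DMF, high dilution (slow addition), rt
Reagents that add atoms: none
Why: Macrolactonisation by intramolecular SN2 alkylation of the cesium carboxylate at the reactive primary allylic bromide closes the 14-membered ring and keeps the alkene geometry (ring CH2 cis to the CH2–O arm).

Step 19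
Reactants: 27 14-membered lactone
Product: 29 (1S,4R,6R,10R,12R)-4-(3-methoxy-3-oxoprop-1-en-2-yl)-1-methyl-7-methylidene-6-(3-methylbut-2-en-1-yl)-12-(prop-1-en-2-yl)bicyclo[8.2.0]dodecane-3-carboxylic acid (either or both C3 epimers), via boron ketene acetal 28 (not isolated)
Conditions: (4S,5S)-2-bromo-4,5-diphenyl-1,3-bis{[3,5-bis(trifluoromethyl)phenyl]sulfonyl}-1,3,2-diazaborolidine (2.2 equiv), i-Pr2NEt, CH2Cl2, −78 °C, then 4 °C; aqueous work-up
Reagents that add atoms: none
Why: The bromoborane and the amine enolise the lactone, the only ester with α-hydrogens, to the chiral boron ketene acetal 28, whose O–C=C unit and 2-(methoxycarbonyl)allyl unit undergo a suprafacial [3,3]-sigmatropic shift through a chair-like six-membered array that joins C3 to C4 and turns the lactone CH2–O carbon into the exocyclic methylene. The closest known reaction type is the enantioselective Ireland–Claisen ring contraction of macrolactones with this diazaborolidine controller. The ten-membered carbocycle closes by contraction of the 14-membered lactone (14 to 10), the new bond forming inside the six-membered pericyclic array and not by end-to-end closure of a ten-atom chain. C4 is set by the face of the E-trisubstituted alkene that meets the ketene acetal, dictated by the twofold-symmetric controller on boron through the chair array in which the ring CH2 cis to the CH2–O arm is axial, while C3 follows from the ketene acetal geometry and is erased in step 20. The step needs chemoselective enolisation (secured because the acrylate ester has no α-hydrogen), bond formation at the alkene CH and not at the CH2–O carbon (fixed by the [3,3] topology) and facial selectivity at C4 (reagent control, with C6 and the cyclobutane centres outside the reacting array).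

Step 20
Reactants: 29 ring-contracted acid
Product: 31 methyl 2-[(1S,4S,6R,10R,12R)-1-methyl-7-methylidene-6-(3-methylbut-2-en-1-yl)-12-(prop-1-en-2-yl)bicyclo[8.2.0]dodecan-4-yl]prop-2-enoate (target), via thiohydroxamate ester 30 (not isolated)
Conditions: 1-hydroxypyridine-2(1H)-thione, DCC, DMAP (cat.), CH2Cl2, dark, rt; then t-BuSH (excess), PhH, hν (visible), rt
Reagents that add atoms: none
Why: Barton reductive decarboxylation: the thiohydroxamate ester fragments on irradiation to the secondary C3 radical, which is reduced by tert-butyl thiol kept in excess to outrun transannular addition to the alkenes, so the helper carboxyl and the C3 stereocentre are removed.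

**Compound list**

1 | (2E,6E)-farnesol | CC(C)=CCC/C(C)=C/CC/C(C)=C/CO | starting material
2 | (2E,6E)-farnesal | CC(C)=CCC/C(C)=C/CC/C(C)=C/C=O | intermediate
3 | (2E,6E)-farnesoic acid | CC(C)=CCC/C(C)=C/CC/C(C)=C/C(O)=O | intermediate
4 | (2E,6E)-farnesoyl chloride | CC(C)=CCC/C(C)=C/CC/C(C)=C/C(Cl)=O | intermediate
5 | (6E)-7,11-dimethyl-3-methylidenedodeca-1,6,10-trien-1-one (vinylketene) | CC(C)=CCC/C(C)=C/CCC(=C)C=C=O | intermediate
6 | rac-(1R,5S,6S)-6-methyl-2-methylidene-6-(4-methylpent-3-en-1-yl)bicyclo[3.1.1]heptan-7-one (racemate; SMILES shows the enantiomer carried on) | C=C1CC[C@@H]2C(=O)[C@H]1[C@@]2(C)CCC=C(C)C | intermediate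
7 | rac-(1R,5R,6S)-6-methyl-2-methylidene-6-(4-methylpent-3-en-1-yl)bicyclo[3.1.1]heptane (racemate; SMILES shows the enantiomer carried on) | C=C1CC[C@@H]2C[C@H]1[C@@]2(C)CCC=C(C)C | intermediate
8 | rac-methyl 3-[(1S,5R,6S)-6-methyl-2-oxobicyclo[3.1.1]heptan-6-yl]propanoate (racemate; SMILES shows the enantiomer carried on) | O=C1CC[C@@H]2C[C@H]1[C@@]2(C)CCC(=O)OC | intermediate
9 | methyl 3-[(1S,5R,6S)-6-methyl-2-oxobicyclo[3.1.1]heptan-6-yl]propanoate (single enantiomer) | O=C1CC[C@@H]2C[C@H]1[C@@]2(C)CCC(=O)OC | intermediate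
10 | methyl 3-[(1S,2S,5R,6S)-2-hydroxy-2,6-dimethylbicyclo[3.1.1]heptan-6-yl]propanoate | C[C@]1(O)CC[C@@H]2C[C@H]1[C@@]2(C)CCC(=O)OC | intermediate
11 | methyl 3-[(1S,2S,4S)-2-acetyl-4-(2-iodoethyl)-1-methylcyclobutyl]propanoate | ICC[C@@H]1C[C@H](C(C)=O)[C@@]1(C)CCC(=O)OC | intermediate
12 | methyl 4,4-dimethoxybutanoate | COC(OC)CCC(=O)OC | starting material
13 | 4,4-dimethoxybutanoic acid | COC(OC)CCC(O)=O | intermediate
14 | (4R)-4-benzyl-1,3-oxazolidin-2-one | O=C1N[C@H](Cc2ccccc2)CO1 | starting material
15 | 4,4-dimethoxybutanoic pivalic anhydride | COC(OC)CCC(=O)OC(=O)C(C)(C)C | intermediate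
16 | (4R)-4-benzyl-3-(4,4-dimethoxybutanoyl)-1,3-oxazolidin-2-one | COC(OC)CCC(=O)N1[C@H](Cc2ccccc2)COC1=O | intermediate
17 | sodium Z-enolate of 16 | [Na+].COC(OC)C/C=C(\[O-])N1[C@H](Cc2ccccc2)COC1=O | intermediate
18 | (4R)-4-benzyl-3-[(2R)-2-(2,2-dimethoxyethyl)-5-methylhex-4-enoyl]-1,3-oxazolidin-2-one | COC(OC)C[C@H](C(=O)N1[C@H](Cc2ccccc2)COC1=O)CC=C(C)C | intermediate
19 | S-ethyl (2R)-2-(2,2-dimethoxyethyl)-5-methylhex-4-enethioate | COC(OC)C[C@H](C(=O)SCC)CC=C(C)C | intermediate
20 | alkylzinc iodide from 11 (iodozincioethyl cyclobutane) | I[Zn]CC[C@@H]1C[C@H](C(C)=O)[C@@]1(C)CCC(=O)OC | intermediate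
21 | methyl 3-[(1S,2S,4R)-2-acetyl-4-[(4R)-4-(2,2-dimethoxyethyl)-7-methyl-3-oxooct-6-en-1-yl]-1-methylcyclobutyl]propanoate | COC(OC)C[C@H](C(=O)CC[C@@H]1C[C@H](C(C)=O)[C@@]1(C)CCC(=O)OC)CC=C(C)C | intermediate
22 | methyl 3-[(1S,2R,4R)-4-[(4R)-4-(2,2-dimethoxyethyl)-7-methyl-3-methylideneoct-6-en-1-yl]-1-methyl-2-(prop-1-en-2-yl)cyclobutyl]propanoate | COC(OC)C[C@H](C(=C)CC[C@@H]1C[C@H](C(C)=C)[C@@]1(C)CCC(=O)OC)CC=C(C)C | intermediate
23 | 3-[(1S,2R,4R)-4-[(4R)-4-(2,2-dimethoxyethyl)-7-methyl-3-methylideneoct-6-en-1-yl]-1-methyl-2-(prop-1-en-2-yl)cyclobutyl]propanoic acid | COC(OC)C[C@H](C(=C)CC[C@@H]1C[C@H](C(C)=C)[C@@]1(C)CCC(O)=O)CC=C(C)C | intermediate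
24 | 3-[(1S,2R,4R)-1-methyl-4-[(4R)-7-methyl-3-methylidene-4-(2-oxoethyl)oct-6-en-1-yl]-2-(prop-1-en-2-yl)cyclobutyl]propanoic acid | O=CC[C@H](C(=C)CC[C@@H]1C[C@H](C(C)=C)[C@@]1(C)CCC(O)=O)CC=C(C)C | intermediate
25 | 3-[(1S,2R,4R)-4-[(4R)-4-[2-hydroxy-3-(methoxycarbonyl)but-3-en-1-yl]-7-methyl-3-methylideneoct-6-en-1-yl]-1-methyl-2-(prop-1-en-2-yl)cyclobutyl]propanoic acid (carbinol epimers) | COC(=O)C(=C)C(O)C[C@H](C(=C)CC[C@@H]1C[C@H](C(C)=C)[C@@]1(C)CCC(O)=O)CC=C(C)C | intermediate
26 | 3-[(1S,2R,4R)-4-[(4R)-4-[(2Z)-3-(bromomethyl)-4-methoxy-4-oxobut-2-en-1-yl]-7-methyl-3-methylideneoct-6-en-1-yl]-1-methyl-2-(prop-1-en-2-yl)cyclobutyl]propanoic acid | COC(=O)/C(CBr)=C/C[C@H](C(=C)CC[C@@H]1C[C@H](C(C)=C)[C@@]1(C)CCC(O)=O)CC=C(C)C | intermediate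
27 | methyl (1S,7E,10R,14R,16R)-1-methyl-11-methylidene-10-(3-methylbut-2-en-1-yl)-4-oxo-16-(prop-1-en-2-yl)-5-oxabicyclo[12.2.0]hexadec-7-ene-7-carboxylate | COC(=O)/C1=C/C[C@@H](CC=C(C)C)C(=C)CC[C@@H]2C[C@H](C(C)=C)[C@@]2(C)CCC(=O)OC1 | intermediate
28 | boron ketene acetal of 27 (O-diazaborolidinyl ketene acetal, geometry at the ketene acetal not specified) | COC(=O)/C1=C/C[C@@H](CC=C(C)C)C(=C)CC[C@@H]2C[C@H](C(C)=C)[C@@]2(C)CC=C(OB3N(S(=O)(=O)c4cc(cc(c4)C(F)(F)F)C(F)(F)F)[C@@H](c4ccccc4)[C@H](c4ccccc4)N3S(=O)(=O)c4cc(cc(c4)C(F)(F)F)C(F)(F)F)OC1 | intermediate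
29 | (1S,4R,6R,10R,12R)-4-(3-methoxy-3-oxoprop-1-en-2-yl)-1-methyl-7-methylidene-6-(3-methylbut-2-en-1-yl)-12-(prop-1-en-2-yl)bicyclo[8.2.0]dodecane-3-carboxylic acid (C3 epimers, centre not specified) | C=C1CC[C@@H]2C[C@H](C(=C)C)[C@@]2(C)CC(C(O)=O)[C@H](C(=C)C(=O)OC)C[C@H]1CC=C(C)C | intermediate
30 | 2-thioxopyridin-1(2H)-yl ester of 29 (thiohydroxamate ester) | C=C1CC[C@@H]2C[C@H](C(=C)C)[C@@]2(C)CC(C(=O)ON3C=CC=CC3=S)[C@H](C(=C)C(=O)OC)C[C@H]1CC=C(C)C | intermediate
31 | methyl 2-[(1S,4S,6R,10R,12R)-1-methyl-7-methylidene-6-(3-methylbut-2-en-1-yl)-12-(prop-1-en-2-yl)bicyclo[8.2.0]dodecan-4-yl]prop-2-enoate | C=C1CC[C@@H]2C[C@H](C(=C)C)[C@@]2(C)CC[C@H](C(=C)C(=O)OC)C[C@H]1CC=C(C)C | target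

**Count and risks**

Total step count: 20. Longest linear sequence: 16 steps (steps 1–8, then 13–20); steps 9–12 make the side-chain thioester 19.

Steps most likely to fail:

1. Step 19. What may go wrong: enolisation at the γ-position of the unsaturated ester instead of the lactone α-position, or attack on the wrong alkene face in a mismatched pairing of controller and substrate, which would give the C4 epimer. Fallback (radical addition–fragmentation instead of a sigmatropic shift, without the lactone tether): it sets out from 26. Coupling with 1-hydroxypyridine-2(1H)-thione and DCC gives the thiohydroxamate ester of 26 F1. Irradiation at high dilution without a hydrogen donor would generate the primary C3 radical, which adds to C4 of the 2-(bromomethyl)alk-2-enoate (10-exo closure) and expels a bromine atom that carries the chain. This forms the C3–C4 bond with loss of CO2 and comes back to the route at 31, with C4 then under substrate control only.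

2. Step 8. What may go wrong: hydrogen abstraction by the alkoxy radical from the syn methyl group (leading to a cyclic ether), or scission of the C1–C2 bond instead of C2–C3. Fallback (polar route through an alkene, no radical): it sets out from 9. KN(SiMe3)2 and PhNTf2 give the enol triflate methyl 3-[(1S,5R,6S)-6-methyl-2-(trifluoromethylsulfonyloxy)bicyclo[3.1.1]hept-2-en-6-yl]propanoate F2. Fe(acac)3-catalysed coupling with MeMgBr gives methyl 3-[(1R,5R,6S)-2,6-dimethylbicyclo[3.1.1]hept-2-en-6-yl]propanoate F3. Ozonolysis with PPh3 work-up gives the keto aldehyde methyl 3-[(1S,2S,4S)-2-acetyl-1-methyl-4-(2-oxoethyl)cyclobutyl]propanoate F4. NaBH4 at −78 °C should reduce only the aldehyde, to methyl 3-[(1S,2S,4S)-2-acetyl-4-(2-hydroxyethyl)-1-methylcyclobutyl]propanoate F5. I2, PPh3 and imidazole then give 11, where the route is rejoined.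

3. Step 6. What may go wrong: too small a rate difference between the two enantiomers, so that the recovered ketone is of low enantiomeric purity. Fallback (separable covalent diastereomers instead of a kinetic resolution): it sets out from 8. Addition of lithiated (S)-N,S-dimethyl-S-phenylsulfoximine to the ketone at −78 °C gives two diastereomeric β-hydroxysulfoximines that are separated on silica. The one derived from the wanted enantiomer, methyl 3-[(1S,2S,5R,6S)-2-hydroxy-6-methyl-2-{[(S)-N-methyl-S-phenylsulfonimidoyl]methyl}bicyclo[3.1.1]heptan-6-yl]propanoate F6, is heated in toluene, which reverses the addition and comes back to the route at 9.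

**Further compounds**

F1 | step 19 | 2-thioxopyridin-1(2H)-yl ester of 26 (thiohydroxamate ester) | COC(=O)/C(CBr)=C/C[C@H](C(=C)CC[C@@H]1C[C@H](C(C)=C)[C@@]1(C)CCC(=O)ON1C=CC=CC1=S)CC=C(C)C
F2 | step 8 | methyl 3-[(1S,5R,6S)-6-methyl-2-(trifluoromethylsulfonyloxy)bicyclo[3.1.1]hept-2-en-6-yl]propanoate | O=S(=O)(OC1=CC[C@@H]2C[C@H]1[C@@]2(C)CCC(=O)OC)C(F)(F)F
F3 | step 8 | methyl 3-[(1R,5R,6S)-2,6-dimethylbicyclo[3.1.1]hept-2-en-6-yl]propanoate | CC1=CC[C@@H]2C[C@H]1[C@@]2(C)CCC(=O)OC
F4 | step 8 | methyl 3-[(1S,2S,4S)-2-acetyl-1-methyl-4-(2-oxoethyl)cyclobutyl]propanoate | O=CC[C@@H]1C[C@H](C(C)=O)[C@@]1(C)CCC(=O)OC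
F5 | step 8 | methyl 3-[(1S,2S,4S)-2-acetyl-4-(2-hydroxyethyl)-1-methylcyclobutyl]propanoate | OCC[C@@H]1C[C@H](C(C)=O)[C@@]1(C)CCC(=O)OC
F6 | step 6 | methyl 3-[(1S,2S,5R,6S)-2-hydroxy-6-methyl-2-{[(S)-N-methyl-S-phenylsulfonimidoyl]methyl}bicyclo[3.1.1]heptan-6-yl]propanoate | CN=[S@@](C[C@]1(O)CC[C@@H]2C[C@H]1[C@@]2(C)CCC(=O)OC)(=O)c1ccccc1
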